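**Plan**

1. Rings: ring A is the benzo ring of the chroman, ring B the pendant aryl, ring C the oxygen heterocycle. Retrosynthesis removes three O-allyl groups, cuts the O1–C2 ether bond of ring C (phenol plus primary alcohol), raises C2 to a lactone carbonyl, and then cuts C3–C4 and O1–C2(acyl).
2. The cut works because O1–C8a–C4a–C4 is an ortho-quinone methide of ring A, and C2–C3 is the carboxyl carbon and α-carbon of a ring B arylacetic acid: a four-atom acceptor and a two-atom enolate.
3. Forward, ring A is carried as a 2-silyloxybenzyl bromide (four steps from 2,4-dihydroxybenzaldehyde). Ring B is carried as an arylacetyl imidazole (seven steps from 2,3,4-trihydroxybenzaldehyde), its 1,1-dimethylallyl group coming from Claisen rearrangement of a prenyl ether.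
4. Ring C closes first as a dihydrocoumarin in a carbene-catalysed [4+2] annulation, is opened by hydride, and closes again as the cyclic ether; deallylation then frees the three phenols.
5. C3 (R) is the only stereocentre. It is set by the chiral triazolium-derived carbene in the annulation and is not touched afterwards (reduction and etherification both occur at C2).

Key step: step 12

Assumption: the (5aR,10bS) antipode of the aminoindanol-derived triazolium salt is taken to deliver the 3R lactone; if the sense of induction proves opposite, the mirror-image salt is used with nothing else changed.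

**Route**

Step 1
Reactants: 1 2,4-dihydroxybenzaldehyde; 2 allyl bromide
Product: 3 4-(allyloxy)-2-hydroxybenzaldehyde
Conditions: allyl bromide (1.1 equiv), KHCO3, DMF, 45 °C
Reagents that add atoms: allyl bromide (2), C=CCBr
Why: Williamson etherification is regioselective because the 4-OH, para to the formyl group and not hydrogen-bonded, is the more acidic and more nucleophilic phenol under a weak base, while the chelated 2-OH stays free.

Step 2
Reactants: 3 4-(allyloxy)-2-hydroxybenzaldehyde
Product: 4 4-(allyloxy)-2-[(tert-butyldimethylsilyl)oxy]benzaldehyde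
Conditions: TBSCl, imidazole, DMF, rt
Reagents that add atoms: tert-butyldimethylsilyl chloride, CC(C)(C)[Si](C)(C)Cl
Why: Imidazole-promoted silylation of a phenol is standard and leaves the aldehyde and allyl ether untouched.

Step 3
Reactants: 4 4-(allyloxy)-2-[(tert-butyldimethylsilyl)oxy]benzaldehyde
Product: 5 {4-(allyloxy)-2-[(tert-butyldimethylsilyl)oxy]phenyl}methanol
Conditions: NaBH4, MeOH/THF, −10 °C, short reaction time; aq. NH4Cl quench
Reagents that add atoms: none
Why: Borohydride reduction of the aldehyde is chemoselective, and low temperature with a prompt buffered quench should prevent migration of the silyl group from the phenol oxygen to the new benzylic alkoxide.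

Step 4
Reactants: 5 {4-(allyloxy)-2-[(tert-butyldimethylsilyl)oxy]phenyl}methanol
Product: 6 [5-(allyloxy)-2-(bromomethyl)phenoxy](tert-butyl)dimethylsilane
Conditions: CBr4, PPh3, CH2Cl2, 0 °C; rapid filtration through Et3N-deactivated silica; used at once
Reagents that add atoms: carbon tetrabromide, BrC(Br)(Br)Br
Why: The Appel reaction converts the electron-rich benzylic alcohol into the bromide under near-neutral conditions that spare the aryl silyl ether, and the labile para-alkoxybenzyl bromide is not stored.

Step 5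
Reactants: 7 2,3,4-trihydroxybenzaldehyde; 8 prenyl bromide
Product: 9 2,3-dihydroxy-4-[(3-methylbut-2-en-1-yl)oxy]benzaldehyde
Conditions: prenyl bromide (1.05 equiv), NaHCO3, DMF, 40 °C, Ar
Reagents that add atoms: prenyl bromide (8), CC(C)=CCBr
Why: Williamson etherification with a weak base should select the 4-OH, which is para to the formyl group and the most acidic of the three phenols, over the flanked 3-OH and the chelated 2-OH.

Step 6
Reactants: 9 2,3-dihydroxy-4-[(3-methylbut-2-en-1-yl)oxy]benzaldehyde
Product: 10 2,3,4-trihydroxy-5-(2-methylbut-3-en-2-yl)benzaldehyde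
Conditions: PhNEt2, 190 °C, sealed tube, Ar, about 2 h
Reagents that add atoms: none
Why: The aromatic Claisen rearrangement ([3,3]) can only deliver the allyl unit to C5, the one free ortho position, and the allylic inversion joins the dimethyl-bearing carbon to the ring, giving the 1,1-dimethylallyl group after tautomerisation.

Step 7
Reactants: 10 2,3,4-trihydroxy-5-(2-methylbut-3-en-2-yl)benzaldehyde; 2 allyl bromide
Product: 11 3,4-bis(allyloxy)-2-hydroxy-5-(2-methylbut-3-en-2-yl)benzaldehyde
Conditions: allyl bromide (2.2 equiv), K2CO3 (2.2 equiv), DMF, 0 °C to rt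
Reagents that add atoms: allyl bromide (2), C=CCBr
Why: In this Williamson etherification the 2-OH is held in a hydrogen bond to the formyl oxygen and is the least nucleophilic phenoxide, so two equivalents of the small, reactive allyl bromide should go to O3 and O4.

Step 8
Reactants: 11 3,4-bis(allyloxy)-2-hydroxy-5-(2-methylbut-3-en-2-yl)benzaldehyde
Product: 12 3,4-bis(allyloxy)-2-methoxy-5-(2-methylbut-3-en-2-yl)benzaldehyde
Conditions: MeI, K2CO3, DMF, 40 °C
Reagents that add atoms: iodomethane, CI
Why: Williamson methylation of the single remaining, chelated phenol is routine with iodomethane and carbonate in DMF.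

Step 9
Reactants: 12 3,4-bis(allyloxy)-2-methoxy-5-(2-methylbut-3-en-2-yl)benzaldehyde
Product: 14 2-[3,4-bis(allyloxy)-2-methoxy-5-(2-methylbut-3-en-2-yl)phenyl]acetonitrile, via N-(1-tosylvinyl)formamide 13 (not isolated)
Conditions: TosMIC, t-BuOK, DME, −40 °C; then MeOH, reflux
Reagents that add atoms: p-toluenesulfonylmethyl isocyanide (TosMIC), Cc1ccc(cc1)S(=O)(=O)C[N+]#[C-]
Why: In the van Leusen reductive cyanation the TosMIC anion adds to the aldehyde, the oxazoline adduct opens to the N-formyl enamine 13, and methanolysis removes the formyl group and expels sulfinate, giving the one-carbon-homologated nitrile.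

Step 10
Reactants: 14 2-[3,4-bis(allyloxy)-2-methoxy-5-(2-methylbut-3-en-2-yl)phenyl]acetonitrile
Product: 15 2-[3,4-bis(allyloxy)-2-methoxy-5-(2-methylbut-3-en-2-yl)phenyl]acetic acid
Conditions: KOH, EtOH/H2O, reflux; then cold 1 M HCl to pH 3
Reagents that add atoms: potassium hydroxide, [K+].[OH-]; water, O
Why: Alkaline hydrolysis of an arylacetonitrile is reliable, and aryl allyl ethers, the methyl ether and the terminal alkene are stable to hot aqueous hydroxide.

Step 11
Reactants: 15 2-[3,4-bis(allyloxy)-2-methoxy-5-(2-methylbut-3-en-2-yl)phenyl]acetic acid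
Product: 16 2-[3,4-bis(allyloxy)-2-methoxy-5-(2-methylbut-3-en-2-yl)phenyl]-1-(1H-imidazol-1-yl)ethan-1-one
Conditions: CDI (1.1 equiv), CH2Cl2, rt; quick cold-water wash, dried, used promptly
Reagents that add atoms: 1,1'-carbonyldiimidazole, O=C(n1ccnc1)n1ccnc1
Why: Carbonyldiimidazole activation gives the acyl imidazole through the acyl imidazole-carboxylate with loss of carbon dioxide, with no racemisable centre and no acid or strong base involved.

Step 12
Reactants: 6 [5-(allyloxy)-2-(bromomethyl)phenoxy](tert-butyl)dimethylsilane; 16 2-[3,4-bis(allyloxy)-2-methoxy-5-(2-methylbut-3-en-2-yl)phenyl]-1-(1H-imidazol-1-yl)ethan-1-one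
Product: 19 (3R)-7-(allyloxy)-3-[3,4-bis(allyloxy)-2-methoxy-5-(2-methylbut-3-en-2-yl)phenyl]chroman-2-one, via ortho-quinone methide 17 (not isolated), via azolium enolate 18 (not isolated)
Conditions: (5aR,10bS)-2-mesityl-5a,10b-dihydro-4H,6H-indeno[2,1-b][1,2,4]triazolo[4,3-d][1,4]oxazin-2-ium tetrafluoroborate (15 mol %), CsF (1.5 equiv), 18-crown-6 (1.5 equiv), 4 Å molecular sieves, THF, −20 °C; 6 (1.4 equiv) added over several hours; short silica plug, carried on at once
Reagents that add atoms: none
Why: Fluoride removes the silyl group of 6 and the phenoxide expels bromide by 1,4-elimination to give quinone methide 17, while the free carbene is acylated by 16 and the released imidazolide deprotonates the acyl azolium to the Z-enolate 18. Michael addition of the enolate carbon of 18 to the exocyclic methylene of 17 forms C3–C4 and rearomatises ring A, and the resulting phenoxide closes O1–C2 on the acyl azolium in a 6-exo-trig lactonisation that releases the carbene. The closest known reaction type is the carbene-catalysed formal [4+2] annulation of fluoride-generated ortho-quinone methides with acyl imidazoles to 3-substituted dihydrocoumarins. C3 is the only new stereocentre and is set by the catalyst, whose aminoindanol-derived backbone shields one face of the enolate so that 17 approaches from the open face. The step needs C- rather than O-alkylation of the enolate, capture of 17 before it oligomerises, and retention of configuration at the acidic α-aryl lactone centre; the soft enolate carbon and Michael acceptor favour the first, slow addition of 6 at low temperature keeps 17 dilute, and brief exposure to base followed by immediate reduction protects C3.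

Step 13
Reactants: 19 (3R)-7-(allyloxy)-3-[3,4-bis(allyloxy)-2-methoxy-5-(2-methylbut-3-en-2-yl)phenyl]chroman-2-one
Product: 20 5-(allyloxy)-2-{(2R)-2-[3,4-bis(allyloxy)-2-methoxy-5-(2-methylbut-3-en-2-yl)phenyl]-3-hydroxypropyl}phenol
Conditions: LiAlH4, THF, −20 to 0 °C; aqueous Rochelle salt work-up
Reagents that add atoms: none
Why: Hydride reduction of the aryl ester is faster than enolisation at C3 at low temperature and carries the lactone through to the phenol and primary alcohol with C3 unchanged, while allyl ethers and the terminal alkene are inert to LiAlH4.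

Step 14
Reactants: 20 5-(allyloxy)-2-{(2R)-2-[3,4-bis(allyloxy)-2-methoxy-5-(2-methylbut-3-en-2-yl)phenyl]-3-hydroxypropyl}phenol
Product: 21 (3R)-7-(allyloxy)-3-[3,4-bis(allyloxy)-2-methoxy-5-(2-methylbut-3-en-2-yl)phenyl]chromane
Conditions: PPh3, DIAD, THF, 0 °C to rt
Reagents that add atoms: none
Why: In this intramolecular Mitsunobu etherification the phenol displaces the activated primary alcohol in a 6-exo-tet closure that forms O1–C2 of ring C without involving the C3 stereocentre.

Step 15
Reactants: 21 (3R)-7-(allyloxy)-3-[3,4-bis(allyloxy)-2-methoxy-5-(2-methylbut-3-en-2-yl)phenyl]chromane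
Product: 22 (3R)-3-[3,4-dihydroxy-2-methoxy-5-(2-methylbut-3-en-2-yl)phenyl]chroman-7-ol
Conditions: Pd(PPh3)4 (10 mol %), morpholine (excess), degassed THF, rt
Reagents that add atoms: none
Why: In this Tsuji–Trost-type deallylation, zerovalent palladium ionises each aryl allyl ether to a π-allyl complex and a phenoxide and morpholine traps the allyl unit, while the 1,1-dimethylallyl group has no allylic leaving group and the methyl ether and C3 are unaffected.

**Compound list**

1 | 2,4-dihydroxybenzaldehyde | O=Cc1ccc(O)cc1O | starting material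
2 | allyl bromide | C=CCBr | starting material
3 | 4-(allyloxy)-2-hydroxybenzaldehyde | O=Cc1ccc(OCC=C)cc1O | intermediate
4 | 4-(allyloxy)-2-[(tert-butyldimethylsilyl)oxy]benzaldehyde | O=Cc1ccc(OCC=C)cc1O[Si](C)(C)C(C)(C)C | intermediate
5 | {4-(allyloxy)-2-[(tert-butyldimethylsilyl)oxy]phenyl}methanol | OCc1ccc(OCC=C)cc1O[Si](C)(C)C(C)(C)C | intermediate
6 | [5-(allyloxy)-2-(bromomethyl)phenoxy](tert-butyl)dimethylsilane | BrCc1ccc(OCC=C)cc1O[Si](C)(C)C(C)(C)C | intermediate
7 | 2,3,4-trihydroxybenzaldehyde | O=Cc1ccc(O)c(O)c1O | starting material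
8 | prenyl bromide (1-bromo-3-methylbut-2-ene) | CC(C)=CCBr | starting material
9 | 2,3-dihydroxy-4-[(3-methylbut-2-en-1-yl)oxy]benzaldehyde | O=Cc1ccc(OCC=C(C)C)c(O)c1O | intermediate
10 | 2,3,4-trihydroxy-5-(2-methylbut-3-en-2-yl)benzaldehyde | O=Cc1cc(C(C)(C)C=C)c(O)c(O)c1O | intermediate
11 | 3,4-bis(allyloxy)-2-hydroxy-5-(2-methylbut-3-en-2-yl)benzaldehyde | O=Cc1cc(C(C)(C)C=C)c(OCC=C)c(OCC=C)c1O | intermediate
12 | 3,4-bis(allyloxy)-2-methoxy-5-(2-methylbut-3-en-2-yl)benzaldehyde | O=Cc1cc(C(C)(C)C=C)c(OCC=C)c(OCC=C)c1OC | intermediate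
13 | N-{2-[3,4-bis(allyloxy)-2-methoxy-5-(2-methylbut-3-en-2-yl)phenyl]-1-tosylethenyl}formamide (present as its potassium salt) | O=CNC(=Cc1cc(C(C)(C)C=C)c(OCC=C)c(OCC=C)c1OC)S(=O)(=O)c1ccc(C)cc1 | intermediate
14 | 2-[3,4-bis(allyloxy)-2-methoxy-5-(2-methylbut-3-en-2-yl)phenyl]acetonitrile | N#CCc1cc(C(C)(C)C=C)c(OCC=C)c(OCC=C)c1OC | intermediate
15 | 2-[3,4-bis(allyloxy)-2-methoxy-5-(2-methylbut-3-en-2-yl)phenyl]acetic acid | OC(=O)Cc1cc(C(C)(C)C=C)c(OCC=C)c(OCC=C)c1OC | intermediate
16 | 2-[3,4-bis(allyloxy)-2-methoxy-5-(2-methylbut-3-en-2-yl)phenyl]-1-(1H-imidazol-1-yl)ethan-1-one | O=C(Cc1cc(C(C)(C)C=C)c(OCC=C)c(OCC=C)c1OC)n1ccnc1 | intermediate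
17 | 3-(allyloxy)-6-methylidenecyclohexa-2,4-dien-1-one (ortho-quinone methide) | C=C1C=CC(OCC=C)=CC1=O | intermediate
18 | (Z)-2-[3,4-bis(allyloxy)-2-methoxy-5-(2-methylbut-3-en-2-yl)phenyl]-1-[(5aR,10bS)-2-mesityl-5a,10b-dihydro-4H,6H-indeno[2,1-b][1,2,4]triazolo[4,3-d][1,4]oxazin-2-ium-1-yl]ethen-1-olate (azolium enolate) | [O-]/C(=C\c1cc(C(C)(C)C=C)c(OCC=C)c(OCC=C)c1OC)c1n2c(n[n+]1-c1c(C)cc(C)cc1C)CO[C@@H]1Cc3ccccc3[C@@H]12 | intermediate
19 | (3R)-7-(allyloxy)-3-[3,4-bis(allyloxy)-2-methoxy-5-(2-methylbut-3-en-2-yl)phenyl]chroman-2-one | C=CC(C)(C)c1cc([C@H]2Cc3ccc(OCC=C)cc3OC2=O)c(OC)c(OCC=C)c1OCC=C | intermediate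
20 | 5-(allyloxy)-2-{(2R)-2-[3,4-bis(allyloxy)-2-methoxy-5-(2-methylbut-3-en-2-yl)phenyl]-3-hydroxypropyl}phenol | OC[C@H](Cc1ccc(OCC=C)cc1O)c1cc(C(C)(C)C=C)c(OCC=C)c(OCC=C)c1OC | intermediate
21 | (3R)-7-(allyloxy)-3-[3,4-bis(allyloxy)-2-methoxy-5-(2-methylbut-3-en-2-yl)phenyl]chromane | C=CC(C)(C)c1cc([C@@H]2COc3cc(OCC=C)ccc3C2)c(OC)c(OCC=C)c1OCC=C | intermediate
22 | (3R)-3-[3,4-dihydroxy-2-methoxy-5-(2-methylbut-3-en-2-yl)phenyl]chroman-7-ol | C=CC(C)(C)c1cc([C@@H]2COc3cc(O)ccc3C2)c(OC)c(O)c1O | target

**Totals**

Total step count: 15.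
Longest linear sequence: 11 steps (steps 5 to 15, from 2,3,4-trihydroxybenzaldehyde).

**Steps most likely to fail**

Step 12. Fluoride or imidazolide may enolise the α-aryl lactone and erode its enantiomeric purity, the hindered ortho-methoxyaryl enolate may discriminate poorly between its faces, and the electron-rich quinone methide may oligomerise before it is captured. The fallback makes the same C3–C4 bond by auxiliary-controlled (Evans) alkylation; it sets out from acid 15 and bromide 6 and returns to the route at diol 20. Acid 15 is treated with pivaloyl chloride and Et3N (THF, −20 °C) to give the mixed pivalic anhydride F1. F1 acylates lithiated (R)-4-benzyl-1,3-oxazolidin-2-one to give the N-arylacetyl oxazolidinone F2. Its sodium Z-enolate (NaN(SiMe3)2, THF, −78 °C) should be alkylated by 6 on the face away from the benzyl group, giving the (2R)-configured alkylated imide F3. LiBH4 (THF, MeOH, 0 °C) then releases the auxiliary and gives the silyl-protected primary alcohol F4. Finally n-Bu4NF (THF, 0 °C) frees the phenol to give 20.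

Step 6. At the rearrangement temperature the ether may fragment with loss of isoprene, the new ortho-(1,1-dimethylallyl)phenol may add across its own alkene or rearrange further, and the unprotected trihydroxyarene may be oxidised. The fallback runs the rearrangement on a fully protected ether and captures the new phenol as an ester as it forms; it sets out from 9 and returns at 10. Both phenols of 9 are protected (MOMCl, NaH, DMF, 0 °C) to give the bis(methoxymethyl) ether F5. Heating F5 in N,N-diethylaniline containing butyric anhydride (185 °C) should give the rearranged aryl butanoate F6. K2CO3 in MeOH cleaves the ester to the phenol F7, and dilute HCl in MeOH at room temperature removes both methoxymethyl groups to give 10.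

Step 7. Regiocontrol may be lost: alkylation at the hindered O4 may lag while the chelated O2 starts to react, leaving mixtures of mono-, bis- and tris-allyl ethers. The fallback methylates O2 while O3 and O4 are tied together, so the later allylation needs no selection; it sets out from 7 and returns at 12. Ph2CCl2 (diphenyl ether, 175 °C) bridges O3 and O4 of 7 to give the diphenylmethylene ketal F8. MeI and K2CO3 in DMF methylate the remaining chelated phenol to give the methyl ether F9. Aqueous AcOH at reflux removes the ketal to give 3,4-dihydroxy-2-methoxybenzaldehyde F10. Prenyl bromide and NaHCO3 in DMF etherify the hydroxyl para to the formyl group to give the prenyl ether F11. Claisen rearrangement as in step 6 gives the 1,1-dimethylallyl catechol F12. Excess allyl bromide with K2CO3 in DMF then alkylates both remaining phenols to give 12.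

**Further compounds**

F1 | step 12 | 2-[3,4-bis(allyloxy)-2-methoxy-5-(2-methylbut-3-en-2-yl)phenyl]acetic pivalic anhydride | CC(C)(C)C(=O)OC(=O)Cc1cc(C(C)(C)C=C)c(OCC=C)c(OCC=C)c1OC
F2 | step 12 | (4R)-4-benzyl-3-{2-[3,4-bis(allyloxy)-2-methoxy-5-(2-methylbut-3-en-2-yl)phenyl]acetyl}-1,3-oxazolidin-2-one | O=C(Cc1cc(C(C)(C)C=C)c(OCC=C)c(OCC=C)c1OC)N1[C@H](Cc2ccccc2)COC1=O
F3 | step 12 | (4R)-3-[(2R)-3-{4-(allyloxy)-2-[(tert-butyldimethylsilyl)oxy]phenyl}-2-[3,4-bis(allyloxy)-2-methoxy-5-(2-methylbut-3-en-2-yl)phenyl]propanoyl]-4-benzyl-1,3-oxazolidin-2-one | O=C([C@H](Cc1ccc(OCC=C)cc1O[Si](C)(C)C(C)(C)C)c1cc(C(C)(C)C=C)c(OCC=C)c(OCC=C)c1OC)N1[C@H](Cc2ccccc2)COC1=O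
F4 | step 12 | (2R)-3-{4-(allyloxy)-2-[(tert-butyldimethylsilyl)oxy]phenyl}-2-[3,4-bis(allyloxy)-2-methoxy-5-(2-methylbut-3-en-2-yl)phenyl]propan-1-ol | OC[C@H](Cc1ccc(OCC=C)cc1O[Si](C)(C)C(C)(C)C)c1cc(C(C)(C)C=C)c(OCC=C)c(OCC=C)c1OC
F5 | step 6 | 2,3-bis(methoxymethoxy)-4-[(3-methylbut-2-en-1-yl)oxy]benzaldehyde | O=Cc1ccc(OCC=C(C)C)c(OCOC)c1OCOC
F6 | step 6 | 4-formyl-2,3-bis(methoxymethoxy)-6-(2-methylbut-3-en-2-yl)phenyl butanoate | CCCC(=O)Oc1c(C(C)(C)C=C)cc(C=O)c(OCOC)c1OCOC
F7 | step 6 | 4-hydroxy-2,3-bis(methoxymethoxy)-5-(2-methylbut-3-en-2-yl)benzaldehyde | O=Cc1cc(C(C)(C)C=C)c(O)c(OCOC)c1OCOC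
F8 | step 7 | 4-hydroxy-2,2-diphenyl-1,3-benzodioxole-5-carbaldehyde | O=Cc1ccc2OC(c3ccccc3)(c3ccccc3)Oc2c1O
F9 | step 7 | 4-methoxy-2,2-diphenyl-1,3-benzodioxole-5-carbaldehyde | O=Cc1ccc2OC(c3ccccc3)(c3ccccc3)Oc2c1OC
F10 | step 7 | 3,4-dihydroxy-2-methoxybenzaldehyde | O=Cc1ccc(O)c(O)c1OC
F11 | step 7 | 3-hydroxy-2-methoxy-4-[(3-methylbut-2-en-1-yl)oxy]benzaldehyde | O=Cc1ccc(OCC=C(C)C)c(O)c1OC
F12 | step 7 | 3,4-dihydroxy-2-methoxy-5-(2-methylbut-3-en-2-yl)benzaldehyde | O=Cc1cc(C(C)(C)C=C)c(O)c(O)c1OC
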